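**Plan**
1. Retrosynthesis: cut the exocyclic C2–acyl bond first (late C-acylation), then the ring bond C1–C6 between the ring carbonyl carbon and the methoxy/prenyl quaternary carbon. This leads back to a flat 4-methoxy-2-pyranone, which is cut at C4–C5 (dioxinone γ-acylation) and at both C–prenyl bonds (enolate alkylations with prenyl bromide).
2. Enabling feature: the carbocycle C1–C6 is a cyclohexa-2,4-dienone with sp3 C6 (C1=O, C2=C3, C4=C5). It is the closed valence isomer of the dienylketene O=C1=C2–C3=C4–C5=C6. The same ketene closed through the oxygen on C5 instead of through C6 is a 2-pyranone (ring A), so ring A is a stable, geometry-locked precursor.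
3. Forward order: dioxinone → keto-dioxinone → 4-hydroxy-2-pyranone (ring A, a temporary ring) → methyl ether → base-triggered opening of ring A and reclosure through carbon to the carbocycle (ring B) → hydrolysis of the helper methyl enol ether → C-acylation.
4. Stereochemistry: the single stereocentre C6 (S) is created in the ring closure of a planar enolate under a recoverable C2-symmetric chiral lithium amide. The racemic stereocentres made earlier are all erased before or in that step.

Key step: step 7

Assumption: keto–enol tautomers of the 1,3,5-tricarbonyl ring are treated as one compound and are drawn in the tautomer of the target SMILES, in which C6 is (S).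

Step 1
Reactants: 1 2,2,6-trimethyl-4H-1,3-dioxin-4-one; 2 1-bromo-3-methylbut-2-ene (prenyl bromide)
Product: 3 2,2-dimethyl-6-(4-methylpent-3-en-1-yl)-4H-1,3-dioxin-4-one
Conditions: LiN(iPr)2 (LDA), THF, DMPU, −78 → −20 °C
Reagents that add atoms: none
Why: Vinylogous enolate alkylation: the lithium dienolate of the dioxinone reacts at its γ-carbon (the C6 methyl group) with the primary allylic bromide by SN2, so the prenyl group arrives without allylic transposition and no stereocentre is formed.

Step 2
Reactants: 4 methoxyacetic acid; 2 1-bromo-3-methylbut-2-ene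
Product: 5 2-methoxy-5-methylhex-4-enoic acid (racemic)
Conditions: LiN(iPr)2 (2.2 equiv), THF, −78 → 0 °C; then 2; 1 M HCl
Reagents that add atoms: none
Why: Dianion (enediolate) alkylation of an α-alkoxyacetic acid at carbon with the allylic bromide; the new stereocentre is deliberately left racemic because it is erased by deprotonation in step 7.

Step 3
Reactants: 5 2-methoxy-5-methylhex-4-enoic acid
Product: 6 2-methoxy-5-methylhex-4-enoyl chloride (racemic, used crude)
Conditions: (COCl)2, DMF (cat.), CH2Cl2, 0 °C → rt
Reagents that add atoms: oxalyl chloride, O=C(Cl)C(Cl)=O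
Why: Acid chloride formation through the chloroiminium (Vilsmeier-type) intermediate under mild conditions that should leave the ether and the trisubstituted alkene untouched.

Step 4
Reactants: 3 2,2-dimethyl-6-(4-methylpent-3-en-1-yl)-4H-1,3-dioxin-4-one; 6 2-methoxy-5-methylhex-4-enoyl chloride
Product: 7 6-[3-methoxy-6-methyl-1-(3-methylbut-2-en-1-yl)-2-oxohept-5-en-1-yl]-2,2-dimethyl-4H-1,3-dioxin-4-one (mixture of racemic diastereomers)
Conditions: LiN(SiMe3)2 (2.1 equiv), THF, −78 °C; then 6, −78 → −30 °C; 1 M HCl
Reagents that add atoms: none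
Why: Crossed Claisen-type C-acylation of the γ-carbon of the dioxinone dienolate by an acid chloride, the second equivalent of base deprotonating the more acidic product; the two new stereocentres need no control because one is erased in step 5 and the other in step 7.

Step 5
Reactants: 7 the keto-dioxinone of step 4
Product: 9 4-hydroxy-6-(1-methoxy-4-methylpent-3-en-1-yl)-5-(3-methylbut-2-en-1-yl)-2H-pyran-2-one, via acylketene 8 (not isolated)
Conditions: toluene (dilute), 110 °C
Reagents that add atoms: none
Why: Retro-hetero-Diels–Alder loss of acetone gives an acylketene that is trapped by the enol oxygen of the neighbouring ketone (6-exo-dig lactonisation) to give the aromatic 4-hydroxy-2-pyranone, the usual fate of 6-(2-oxoalkyl)dioxinones; the stereocentre carrying the prenyl group becomes sp2.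

Step 6
Reactants: 9 the 4-hydroxy-2-pyranone of step 5
Product: 10 4-methoxy-6-(1-methoxy-4-methylpent-3-en-1-yl)-5-(3-methylbut-2-en-1-yl)-2H-pyran-2-one (racemic)
Conditions: Me2SO4, K2CO3, acetone, 56 °C
Reagents that add atoms: dimethyl sulfate, COS(=O)(=O)OC
Why: Williamson-type O-methylation of the vinylogous acid, known to give 4-methoxy-2-pyranones; the methyl group is a helper that removes the acidic OH so that the side-chain CH is the only site a base can use in step 7.

Step 7
Reactants: 10 the 4-methoxy-2-pyranone of step 6
Product: 14 (6S)-5-hydroxy-3,6-dimethoxy-4,6-bis(3-methylbut-2-en-1-yl)cyclohexa-2,4-dien-1-one, via lithium pyranolate 11 (not isolated), via lithium oxido-dienylketene 12 (not isolated), via lithium dienolate 13 (not isolated)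
Conditions: lithium amide made from C2-symmetric N1,N3-bis[1-phenyl-2-(piperidin-1-yl)ethyl]propane-1,3-diamine (1.1 equiv; the enantiomer that gives 6S) and n-BuLi (1.05 equiv), THF, −78 °C; add 10; −78 → 0 °C; then 1 M HCl
Reagents that add atoms: none
Why: Proposed new method: the amide removes the only proton whose loss gives a conjugated anion (the side-chain CH that becomes C6; C4 is fully substituted), and the 6-alkylidene-pyranolate 11 then expels its ring oxygen from the acyl carbon (E1cB acyl–oxygen cleavage, a retro-oxa-6π opening) to give the lithium enolate 12 of a dienylketene, which closes between C1 and C6 to the vinylogous carboxylate 13. The closest known reaction types are ketene formation from lithium enolates of aryl and enol esters, the thermal closure of dienylketenes to cyclohexa-2,4-dienones (dark step of the Barton–Quinkert reaction and last step of the Moore and Danheiser annulations), the alkoxide-mediated pyranone-to-phloroglucinol Claisen isomerisation, and enolate C–C bond formation inside chiral lithium amide or amine aggregates. The carbocycle (ring B) is closed by a thermal 6π disrotatory electrocyclisation of C1=C2–C3=C4–C5=C6, which is at the same time a 6-(enolendo)-exo-dig attack of the enolate carbon on the sp ketene carbon. The new stereocentre C6 arises from a planar enolate and is controlled by the C2-symmetric tetramine that stays chelated to the lithium on the enolate oxygen next to C6 and should shield one face of C6; the sense of induction has to be established. The step needs closure through carbon and not through oxygen, the s-cis,s-cis shape of the ketene, and a single enolate site: closure through oxygen only regenerates 11 and is reversible whereas closure through carbon is irreversible, ring A fixes C2 and C5 cis on C3=C4 (so the ketene is born U-shaped and the C4 prenyl group points away from it), and the fully substituted C4 leaves C6 as the only enolisable position. Because deprotonation erases the racemic CH(OMe) centre of 10, both enantiomers of 10 converge on the same intermediate.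

Step 8
Reactants: 14 the dienone of step 7
Product: 15 (6S)-3,5-dihydroxy-6-methoxy-4,6-bis(3-methylbut-2-en-1-yl)cyclohexa-2,4-dien-1-one (enol form of the 1,3,5-trione)
Conditions: 2 M HCl, THF, 40 °C
Reagents that add atoms: water, O
Why: Acid hydrolysis of a vinylogous methyl ester (addition–elimination of water at C3) removes the helper methyl group selectively, because the C6 methoxy group is a plain tertiary alkyl ether; C6 is quaternary and not enolisable, so its configuration is kept.

Step 9
Reactants: 15 the trione of step 8; 16 3-phenylpropanoic acid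
Product: 18 (6S)-3,5-dihydroxy-6-methoxy-4,6-bis(3-methylbut-2-en-1-yl)-2-(3-phenylpropanoyl)cyclohexa-2,4-dien-1-one, via enol ester 17 (not isolated)
Conditions: DCC, DMAP, CH2Cl2, 0 °C → rt
Reagents that add atoms: none
Why: Carbodiimide O-acylation of the enolised trione followed by DMAP-mediated O→C acyl migration (a Fries-type 1,3-shift, well known for cyclic 1,3-diones) should end at C2, the only carbon whose acylation gives the chelated, fully enolised β-triketone; acylation at the prenyl-bearing C4 would be reversible, and C6 is not touched.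

**Compound list**
1 | 2,2,6-trimethyl-4H-1,3-dioxin-4-one | CC1=CC(=O)OC(C)(C)O1 | starting material
2 | 1-bromo-3-methylbut-2-ene | CC(C)=CCBr | starting material
3 | 2,2-dimethyl-6-(4-methylpent-3-en-1-yl)-4H-1,3-dioxin-4-one | CC(C)=CCCC1=CC(=O)OC(C)(C)O1 | intermediate
4 | methoxyacetic acid | COCC(=O)O | starting material
5 | 2-methoxy-5-methylhex-4-enoic acid (racemic) | COC(CC=C(C)C)C(=O)O | intermediate
6 | 2-methoxy-5-methylhex-4-enoyl chloride (racemic) | COC(CC=C(C)C)C(Cl)=O | intermediate
7 | 6-[3-methoxy-6-methyl-1-(3-methylbut-2-en-1-yl)-2-oxohept-5-en-1-yl]-2,2-dimethyl-4H-1,3-dioxin-4-one (diastereomer mixture) | CC1(C)OC(=CC(=O)O1)C(CC=C(C)C)C(=O)C(OC)CC=C(C)C | intermediate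
8 | 6-methoxy-9-methyl-4-(3-methylbut-2-en-1-yl)deca-1,8-diene-1,3,5-trione (acylketene) | O=C=CC(=O)C(CC=C(C)C)C(=O)C(OC)CC=C(C)C | intermediate (not isolated)
9 | 4-hydroxy-6-(1-methoxy-4-methylpent-3-en-1-yl)-5-(3-methylbut-2-en-1-yl)-2H-pyran-2-one (racemic) | COC(CC=C(C)C)C1=C(CC=C(C)C)C(O)=CC(=O)O1 | intermediate
10 | 4-methoxy-6-(1-methoxy-4-methylpent-3-en-1-yl)-5-(3-methylbut-2-en-1-yl)-2H-pyran-2-one (racemic) | COC(CC=C(C)C)C1=C(CC=C(C)C)C(OC)=CC(=O)O1 | intermediate
11 | lithium 4-methoxy-6-(1-methoxy-4-methylpent-3-en-1-ylidene)-5-(3-methylbut-2-en-1-yl)-6H-pyran-2-olate | [Li+].[O-]C1=CC(OC)=C(CC=C(C)C)C(=C(OC)CC=C(C)C)O1 | intermediate (not isolated)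
12 | lithium (3E)-3,6-dimethoxy-9-methyl-4-(3-methylbut-2-en-1-yl)-1-oxodeca-1,3,5,8-tetraen-5-olate (C2 and C5 cis on C3=C4; C5=C6 geometry not specified) | [Li+].O=C=C/C(OC)=C(/CC=C(C)C)C([O-])=C(OC)CC=C(C)C | intermediate (not isolated)
13 | lithium salt of 14 (O–Li on C5) | [Li+].CO[C@]1(CC=C(C)C)C(=O)C=C(OC)C(CC=C(C)C)=C1[O-] | intermediate (not isolated)
14 | (6S)-5-hydroxy-3,6-dimethoxy-4,6-bis(3-methylbut-2-en-1-yl)cyclohexa-2,4-dien-1-one | CO[C@]1(CC=C(C)C)C(=O)C=C(OC)C(CC=C(C)C)=C1O | intermediate
15 | (6S)-3,5-dihydroxy-6-methoxy-4,6-bis(3-methylbut-2-en-1-yl)cyclohexa-2,4-dien-1-one | CO[C@]1(CC=C(C)C)C(=O)C=C(O)C(CC=C(C)C)=C1O | intermediate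
16 | 3-phenylpropanoic acid | OC(=O)CCc1ccccc1 | starting material
17 | 3-O-(3-phenylpropanoyl) enol ester of 15 (one of the possible O-acyl regioisomers) | CO[C@]1(CC=C(C)C)C(=O)C=C(OC(=O)CCc2ccccc2)C(CC=C(C)C)=C1O | intermediate (not isolated)
18 | (6S)-3,5-dihydroxy-6-methoxy-4,6-bis(3-methylbut-2-en-1-yl)-2-(3-phenylpropanoyl)cyclohexa-2,4-dien-1-one | CO[C@]1(CC=C(C)C)C(=O)C(C(=O)CCc2ccccc2)=C(O)C(CC=C(C)C)=C1O | target

Total step count: 9. Longest linear sequence: 8 steps (steps 2 to 9, from methoxyacetic acid).

**Steps most likely to fail**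

Step 7 (proposed new method). The pyranolate may fail to open before it decomposes. The transient ketene may be captured by the secondary amine nitrogens of the tetramine. Facial discrimination at C6 may be poor. The fallback uses known chemistry, sets out from 10 and comes back at 14. Heating 10 with NaOMe in MeOH opens the lactone to methyl (2E)-3,6-dimethoxy-9-methyl-4-(3-methylbut-2-en-1-yl)-5-oxodeca-2,8-dienoate F1. Under the same equilibrating conditions F1 closes by a Claisen (Dieckmann-type) condensation of the C6 enolate on the ester to racemic 5-hydroxy-3,6-dimethoxy-4,6-bis(3-methylbut-2-en-1-yl)cyclohexa-2,4-dien-1-one F2. Preparative chromatography on a chiral stationary phase then separates 14 from its (6R)-enantiomer F3.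

Step 4. Acylation of the hindered secondary dienolate may be slow, and O-acylation or α-acylation may compete. The fallback reverses the order of the two C–C bond formations, sets out from 1 and 6 and comes back at 7. The unsubstituted dienolate of 1 (LiN(SiMe3)2, THF, −78 °C) is acylated at its methyl carbon with 6 to give 6-(3-methoxy-6-methyl-2-oxohept-5-en-1-yl)-2,2-dimethyl-4H-1,3-dioxin-4-one F4. Its doubly activated CH2 group is then C-alkylated with 2 (K2CO3, acetone).

Step 8. The enol oxygens may add to the prenyl double bonds under acid (cyclic ether formation), or hydrolysis of the electron-rich vinylogous ester may stall. The fallback changes the helper group so that no acid is needed, sets out from 9 and comes back at 15. Compound 9 is O-alkylated with allyl bromide (K2CO3, acetone) to give 6-(1-methoxy-4-methylpent-3-en-1-yl)-5-(3-methylbut-2-en-1-yl)-4-(prop-2-en-1-yloxy)-2H-pyran-2-one F5. F5 is carried through the conditions of step 7 to (6S)-5-hydroxy-6-methoxy-4,6-bis(3-methylbut-2-en-1-yl)-3-(prop-2-en-1-yloxy)cyclohexa-2,4-dien-1-one F6. The allyl group is then removed under neutral conditions with Pd(PPh3)4 (zerovalent palladium) and morpholine in THF.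

Further compounds
F1 | step 7 | methyl (2E)-3,6-dimethoxy-9-methyl-4-(3-methylbut-2-en-1-yl)-5-oxodeca-2,8-dienoate | COC(=O)/C=C(/OC)C(CC=C(C)C)C(=O)C(OC)CC=C(C)C
F2 | step 7 | racemic 5-hydroxy-3,6-dimethoxy-4,6-bis(3-methylbut-2-en-1-yl)cyclohexa-2,4-dien-1-one | COC1(CC=C(C)C)C(=O)C=C(OC)C(CC=C(C)C)=C1O
F3 | step 7 | (6R)-5-hydroxy-3,6-dimethoxy-4,6-bis(3-methylbut-2-en-1-yl)cyclohexa-2,4-dien-1-one | CO[C@@]1(CC=C(C)C)C(=O)C=C(OC)C(CC=C(C)C)=C1O
F4 | step 4 | 6-(3-methoxy-6-methyl-2-oxohept-5-en-1-yl)-2,2-dimethyl-4H-1,3-dioxin-4-one | CC1(C)OC(=CC(=O)O1)CC(=O)C(OC)CC=C(C)C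
F5 | step 8 | 6-(1-methoxy-4-methylpent-3-en-1-yl)-5-(3-methylbut-2-en-1-yl)-4-(prop-2-en-1-yloxy)-2H-pyran-2-one | C=CCOC1=CC(=O)OC(C(OC)CC=C(C)C)=C1CC=C(C)C
F6 | step 8 | (6S)-5-hydroxy-6-methoxy-4,6-bis(3-methylbut-2-en-1-yl)-3-(prop-2-en-1-yloxy)cyclohexa-2,4-dien-1-one | CO[C@]1(CC=C(C)C)C(=O)C=C(OCC=C)C(CC=C(C)C)=C1O
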